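**Plan**
- Retrosynthesis: remove the benzyl group from the 3'-OH, then open ring C at O1–C2 (oxidative cyclisation) and C2–C3 (aldol) to give acetophenone 11 and aldehyde 13. Ring A is then cut at C4a–C8a (electrocyclisation) and C5–C6 (organolithium addition).
- Enabling feature: C8a, C8, C7 and C6 of ring A are four adjacent oxygen-bearing carbons, the same pattern as the four ring carbons of dimethyl squarate. C5 and C4a come from an E-alkene that also carries C4 (as a dioxolane) and C3 (the methyl group).
- Forward order: ketal alkyne, E-vinylstannane, vinyllithium addition to the squarate with O-methylation (7), thermal ring expansion closing ring A (10), ketone release (11), aldol attachment of ring B (15), closure of ring C (18), debenzylation (19).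
- Stereochemistry: the target has no stereocentre. Only the E geometry of the vinyl metal (set by hydrostannation) matters, and the racemic centre of 7 disappears on aromatisation.
- Assumption: but-3-yn-2-one, dimethyl squarate and 3-hydroxy-4,5-dimethoxybenzaldehyde are taken as commercial.

Key step: step 4

**Route**

Step 1
Reactants: 1 but-3-yn-2-one
Product: 2 2-ethynyl-2-methyl-1,3-dioxolane
Conditions: 1,2-bis(trimethylsilyloxy)ethane, Me3SiOSO2CF3 (cat.), CH2Cl2, −78 to 0 °C; pyridine quench
Reagents that add atoms: 1,2-bis(trimethylsilyloxy)ethane, C[Si](C)(C)OCCO[Si](C)(C)C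
Why: Noyori ketalisation runs under aprotic conditions at low temperature, so the terminal ynone should be ketalised without conjugate addition of the diol, driven by formation of the strong Si–O–Si bond.

Step 2
Reactants: 2 2-ethynyl-2-methyl-1,3-dioxolane
Product: 3 tributyl[(E)-2-(2-methyl-1,3-dioxolan-2-yl)ethenyl]stannane
Conditions: Bu3SnH (1.1 equiv), 2,2'-azobis(2-methylpropanenitrile) (cat.), toluene, 85 °C
Reagents that add atoms: tributyltin hydride, CCCC[SnH](CCCC)CCCC
Why: Radical-chain hydrostannation of a terminal alkyne places tin on the terminal carbon, and reversible stannyl-radical addition at 85 °C should equilibrate the alkene to the E isomer, the quaternary ketal carbon disfavouring the internal regioisomer and the Z form.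

Step 3
Reactants: 3 tributyl[(E)-2-(2-methyl-1,3-dioxolan-2-yl)ethenyl]stannane; 4 dimethyl squarate (3,4-dimethoxycyclobut-3-ene-1,2-dione)
Product: 7 2,3,4-trimethoxy-4-[(E)-2-(2-methyl-1,3-dioxolan-2-yl)ethenyl]cyclobut-2-en-1-one (racemic), via vinyllithium 5 (not isolated), via lithium alkoxide 6 (not isolated)
Conditions: n-BuLi (1.0 equiv), THF, −78 °C; cannulate into 4, THF, −78 °C; MeOTf (1.5 equiv), −78 to 0 °C; aq. NaHCO3
Reagents that add atoms: methyl trifluoromethanesulfonate, COS(=O)(=O)C(F)(F)F
Why: Tin–lithium exchange retains the alkene geometry, the vinyllithium adds 1,2 to one of the two equivalent squarate carbonyls, and the tertiary lithium alkoxide is O-methylated in situ by the triflate; the new quaternary centre forms as a racemate and is destroyed in step 4.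

Step 4
Reactants: 7 2,3,4-trimethoxy-4-[(E)-2-(2-methyl-1,3-dioxolan-2-yl)ethenyl]cyclobut-2-en-1-one
Product: 10 2-(2-hydroxy-3,4,5-trimethoxyphenyl)-2-methyl-1,3-dioxolane, via dienylketene 8 (not isolated), via cyclohexadienone 9 (not isolated)
Conditions: degassed toluene (0.02 M), 110 °C, N2 (p-xylene, 138 °C, if conversion is slow)
Reagents that add atoms: none
Why: Heating cleaves the C1–C4 bond of the cyclobutenone in a conrotatory four-electron electrocyclic opening to dienylketene 8, which closes by a disrotatory six-electron electrocyclisation between the ketene carbon (future C8a) and the distal alkene carbon (future C4a) to dienone 9, and 9 aromatises by enolisation to phenol 10. The closest known reaction type is the Moore ring expansion of 4-alkenyl-4-alkoxycyclobutenones made from squarate esters, an established route to hydroquinone monoethers. Ring A is closed as a six-membered carbocycle by thermal 6π electrocyclisation of a ketene-terminated triene. No stereocentre is created: the centre of 7 becomes sp2 on ring opening and the sp3 carbon of 9 is lost on tautomerisation. The step needs the alkenyl group to rotate inward towards the ketene; the donor 4-methoxy group secures this by its strong preference for outward rotation, and reversible ring opening returns any wrongly rotated ketene to 7. The E alkene keeps the dioxolane on the outside of the closing terminus.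

Step 5
Reactants: 10 2-(2-hydroxy-3,4,5-trimethoxyphenyl)-2-methyl-1,3-dioxolane
Product: 11 1-(2-hydroxy-3,4,5-trimethoxyphenyl)ethan-1-one
Conditions: 1 M HCl, THF, rt
Reagents that add atoms: water, O
Why: Acid-catalysed acetal hydrolysis should be fast because the oxocarbenium ion is benzylic and the ketone is stabilised by hydrogen bonding to the ortho hydroxyl, while aryl methyl ethers are inert to dilute acid.

Step 6
Reactants: 12 3-hydroxy-4,5-dimethoxybenzaldehyde
Product: 13 3-(benzyloxy)-4,5-dimethoxybenzaldehyde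
Conditions: BnBr, K2CO3, DMF, rt
Reagents that add atoms: benzyl bromide, BrCc1ccccc1
Why: Williamson ether synthesis on the only phenol, with a weak base that leaves the non-enolisable aldehyde untouched.

Step 7
Reactants: 11 1-(2-hydroxy-3,4,5-trimethoxyphenyl)ethan-1-one; 13 3-(benzyloxy)-4,5-dimethoxybenzaldehyde
Product: 15 (E)-3-[3-(benzyloxy)-4,5-dimethoxyphenyl]-1-(2-hydroxy-3,4,5-trimethoxyphenyl)prop-2-en-1-one, via aldol adduct 14 (not isolated)
Conditions: KOH (50% aq., excess), EtOH, rt; then 1 M HCl
Reagents that add atoms: none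
Why: Claisen–Schmidt condensation, in which the methyl ketone enolate adds to the non-enolisable aldehyde and E1cB dehydration of the aldol gives the conjugated E enone under thermodynamic control.

Step 8
Reactants: 15 (E)-3-[3-(benzyloxy)-4,5-dimethoxyphenyl]-1-(2-hydroxy-3,4,5-trimethoxyphenyl)prop-2-en-1-one
Product: 18 2-[3-(benzyloxy)-4,5-dimethoxyphenyl]-6,7,8-trimethoxy-4H-chromen-4-one, via flavanone 16 (not isolated), via 3-iodoflavanone 17 (not isolated)
Conditions: I2 (0.1 equiv), DMSO, 120 °C; aq. Na2S2O3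
Reagents that add atoms: none
Why: Iodine/DMSO oxidative cyclisation of a 2'-hydroxychalcone, in which 6-endo oxa-Michael closure, alpha-iodination and loss of HI give the flavone while DMSO reoxidises HI to I2, a sequence well precedented for polymethoxylated 2'-hydroxychalcones.

Step 9
Reactants: 18 2-[3-(benzyloxy)-4,5-dimethoxyphenyl]-6,7,8-trimethoxy-4H-chromen-4-one
Product: 19 2-(3-hydroxy-4,5-dimethoxyphenyl)-6,7,8-trimethoxy-4H-chromen-4-one
Conditions: H2 (1 atm), 10% Pd/C, EtOAc–MeOH, rt
Reagents that add atoms: none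
Why: Catalytic hydrogenolysis of a benzyl aryl ether over Pd/C should be much faster than reduction of the flavone C2–C3 double bond, and the methyl ethers are untouched.

**Compound list**
1 | but-3-yn-2-one | CC(=O)C#C | starting material
2 | 2-ethynyl-2-methyl-1,3-dioxolane | CC1(C#C)OCCO1 | intermediate
3 | tributyl[(E)-2-(2-methyl-1,3-dioxolan-2-yl)ethenyl]stannane | CCCC[Sn](CCCC)(CCCC)/C=C/C1(C)OCCO1 | intermediate
4 | dimethyl squarate (3,4-dimethoxycyclobut-3-ene-1,2-dione) | COC1=C(OC)C(=O)C1=O | starting material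
5 | [(E)-2-(2-methyl-1,3-dioxolan-2-yl)ethenyl]lithium (vinyllithium; not isolated) | [Li]/C=C/C1(C)OCCO1 | intermediate
6 | lithium 2,3-dimethoxy-1-[(E)-2-(2-methyl-1,3-dioxolan-2-yl)ethenyl]-4-oxocyclobut-2-en-1-olate (racemic; not isolated) | COC1=C(OC)C([O-])(/C=C/C2(C)OCCO2)C1=O.[Li+] | intermediate
7 | 2,3,4-trimethoxy-4-[(E)-2-(2-methyl-1,3-dioxolan-2-yl)ethenyl]cyclobut-2-en-1-one (racemic) | COC1=C(OC)C(OC)(/C=C/C2(C)OCCO2)C1=O | intermediate
8 | (3Z,5E)-2,3,4-trimethoxy-6-(2-methyl-1,3-dioxolan-2-yl)hexa-1,3,5-trien-1-one (dienylketene; not isolated) | O=C=C(OC)/C(OC)=C(OC)\C=C\C1(C)OCCO1 | intermediate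
9 | 2,3,4-trimethoxy-6-(2-methyl-1,3-dioxolan-2-yl)cyclohexa-2,4-dien-1-one (racemic; not isolated) | COC1=CC(C2(C)OCCO2)C(=O)C(OC)=C1OC | intermediate
10 | 2-(2-hydroxy-3,4,5-trimethoxyphenyl)-2-methyl-1,3-dioxolane | CC1(OCCO1)c1cc(OC)c(OC)c(OC)c1O | intermediate
11 | 1-(2-hydroxy-3,4,5-trimethoxyphenyl)ethan-1-one | CC(=O)c1cc(OC)c(OC)c(OC)c1O | intermediate
12 | 3-hydroxy-4,5-dimethoxybenzaldehyde | COc1cc(C=O)cc(O)c1OC | starting material
13 | 3-(benzyloxy)-4,5-dimethoxybenzaldehyde | COc1cc(C=O)cc(OCc2ccccc2)c1OC | intermediate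
14 | 3-[3-(benzyloxy)-4,5-dimethoxyphenyl]-3-hydroxy-1-(2-hydroxy-3,4,5-trimethoxyphenyl)propan-1-one (racemic aldol adduct; not isolated) | COc1cc(C(O)CC(=O)c2cc(OC)c(OC)c(OC)c2O)cc(OCc2ccccc2)c1OC | intermediate
15 | (E)-3-[3-(benzyloxy)-4,5-dimethoxyphenyl]-1-(2-hydroxy-3,4,5-trimethoxyphenyl)prop-2-en-1-one | COc1cc(/C=C/C(=O)c2cc(OC)c(OC)c(OC)c2O)cc(OCc2ccccc2)c1OC | intermediate
16 | 2-[3-(benzyloxy)-4,5-dimethoxyphenyl]-6,7,8-trimethoxy-2,3-dihydro-4H-chromen-4-one (racemic flavanone; not isolated) | COc1cc(C2CC(=O)c3cc(OC)c(OC)c(OC)c3O2)cc(OCc2ccccc2)c1OC | intermediate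
17 | 2-[3-(benzyloxy)-4,5-dimethoxyphenyl]-3-iodo-6,7,8-trimethoxy-2,3-dihydro-4H-chromen-4-one (racemic; C2/C3 relative configuration not controlled; not isolated) | COc1cc(C2Oc3c(OC)c(OC)c(OC)cc3C(=O)C2I)cc(OCc2ccccc2)c1OC | intermediate
18 | 2-[3-(benzyloxy)-4,5-dimethoxyphenyl]-6,7,8-trimethoxy-4H-chromen-4-one | COc1cc(-c2cc(=O)c3cc(OC)c(OC)c(OC)c3o2)cc(OCc2ccccc2)c1OC | intermediate
19 | 2-(3-hydroxy-4,5-dimethoxyphenyl)-6,7,8-trimethoxy-4H-chromen-4-one | COc1cc(-c2cc(=O)c3cc(OC)c(OC)c(OC)c3o2)cc(O)c1OC | target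

**Step count**
Total steps: 9. Longest linear sequence: 8 (steps 1, 2, 3, 4, 5, 7, 8, 9); step 6 is a one-step side branch.

**Steps most likely to fail**

Step 3. The tin–lithium exchange may stay incomplete, so that residual n-BuLi transfers a butyl group to the squarate, and tetrabutylstannane may complicate isolation of the thermally sensitive product. The fallback sets out from 3 and generates the nucleophile by halogen–lithium exchange instead. Iododestannylation (I2, CH2Cl2, 0 °C) should give 2-[(E)-2-iodoethenyl]-2-methyl-1,3-dioxolane F1 with retention of geometry. Treatment of F1 with t-BuLi (2 equiv) in Et2O at −78 °C should form the vinyllithium irreversibly and free of any butyl nucleophile. The route is rejoined at 5, which is added to 4 and methylated as before.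

Step 4. Ring opening of the fully substituted methyl ether may need temperatures at which the ketene is consumed by intermolecular addition or the electron-rich phenol is oxidised. The fallback carries the C4 oxygen through the ring expansion as a free hydroxyl and methylates afterwards, which also removes any dependence on the alkoxide methylation. It sets out from 6 and returns at 11.
- Quenching 6 with aqueous NH4Cl at −78 °C should give 4-hydroxy-2,3-dimethoxy-4-[(E)-2-(2-methyl-1,3-dioxolan-2-yl)ethenyl]cyclobut-2-en-1-one F2.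
- Thermolysis of F2 in degassed dioxane at reflux should pass through (3Z,5E)-4-hydroxy-2,3-dimethoxy-6-(2-methyl-1,3-dioxolan-2-yl)hexa-1,3,5-trien-1-one F3 and 4-hydroxy-2,3-dimethoxy-6-(2-methyl-1,3-dioxolan-2-yl)cyclohexa-2,4-dien-1-one F4 to the hydroquinone 2-(2,5-dihydroxy-3,4-dimethoxyphenyl)-2-methyl-1,3-dioxolane F5.
- 1 M HCl in THF should convert F5 into 1-(2,5-dihydroxy-3,4-dimethoxyphenyl)ethan-1-one F6.
- MeI (1 equiv), K2CO3, acetone under N2 should methylate only the hydroxyl that is not hydrogen-bonded to the ketone, giving 11.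

Step 8. Electrophilic iodination of the electron-rich rings or ether cleavage by HI at 120 °C may compete with dehydrogenation, or the reaction may stall at the flavanone. The fallback builds C2 at the ketone oxidation level so that no oxidant is needed. It sets out from 13 and 11 and returns at 18.
- Pinnick oxidation of 13 (NaClO2, NaH2PO4, 2-methylbut-2-ene, t-BuOH–H2O) should give 3-(benzyloxy)-4,5-dimethoxybenzoic acid F7.
- Esterification of F7 with 11 (EDC hydrochloride, 4-(dimethylamino)pyridine, CH2Cl2) should give 2-acetyl-4,5,6-trimethoxyphenyl 3-(benzyloxy)-4,5-dimethoxybenzoate F8.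
- Baker–Venkataraman acyl shift of F8 (KOH, pyridine, 50 °C) should give 1-[3-(benzyloxy)-4,5-dimethoxyphenyl]-3-(2-hydroxy-3,4,5-trimethoxyphenyl)propane-1,3-dione F9.
- Cyclodehydration of F9 (H2SO4 cat., AcOH, 90 °C) should give 18.

**Further compounds**
F1 | step 3 | 2-[(E)-2-iodoethenyl]-2-methyl-1,3-dioxolane | CC1(/C=C/I)OCCO1
F2 | step 4 | 4-hydroxy-2,3-dimethoxy-4-[(E)-2-(2-methyl-1,3-dioxolan-2-yl)ethenyl]cyclobut-2-en-1-one (racemic) | COC1=C(OC)C(O)(/C=C/C2(C)OCCO2)C1=O
F3 | step 4 | (3Z,5E)-4-hydroxy-2,3-dimethoxy-6-(2-methyl-1,3-dioxolan-2-yl)hexa-1,3,5-trien-1-one (not isolated) | O=C=C(OC)/C(OC)=C(O)\C=C\C1(C)OCCO1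
F4 | step 4 | 4-hydroxy-2,3-dimethoxy-6-(2-methyl-1,3-dioxolan-2-yl)cyclohexa-2,4-dien-1-one (racemic; not isolated) | OC1=CC(C2(C)OCCO2)C(=O)C(OC)=C1OC
F5 | step 4 | 2-(2,5-dihydroxy-3,4-dimethoxyphenyl)-2-methyl-1,3-dioxolane | CC1(OCCO1)c1cc(O)c(OC)c(OC)c1O
F6 | step 4 | 1-(2,5-dihydroxy-3,4-dimethoxyphenyl)ethan-1-one | CC(=O)c1cc(O)c(OC)c(OC)c1O
F7 | step 8 | 3-(benzyloxy)-4,5-dimethoxybenzoic acid | COc1cc(C(=O)O)cc(OCc2ccccc2)c1OC
F8 | step 8 | 2-acetyl-4,5,6-trimethoxyphenyl 3-(benzyloxy)-4,5-dimethoxybenzoate | CC(=O)c1cc(OC)c(OC)c(OC)c1OC(=O)c1cc(OC)c(OC)c(OCc2ccccc2)c1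
F9 | step 8 | 1-[3-(benzyloxy)-4,5-dimethoxyphenyl]-3-(2-hydroxy-3,4,5-trimethoxyphenyl)propane-1,3-dione | COc1cc(C(=O)CC(=O)c2cc(OC)c(OC)c(OC)c2O)cc(OCc2ccccc2)c1OC
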